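## Structural features

The target, 5-(6-bromo-4-methoxy-1H-indol-3-yl)-2-(5-bromo-1H-pyrrol-2-yl)oxazole (22), is a flat chain of three aromatic heterocycles. Indole C3 is bonded to oxazole C5, and oxazole C2 is bonded to pyrrole C2. Indole C2 and oxazole C4 carry hydrogen, the indole benzenoid ring carries OMe at C4 and Br at C6, and the pyrrole carries Br at C5. There is no stereocentre, so no stereochemical relationship has to be set or preserved. The fragile parts are the 2-bromopyrrole unit (acid, light, electrophiles), the electron-rich methoxyindole (oxidants, electrophiles), the two N–H groups (nucleophilic toward arynes and alkylating agents) and the two C–Br bonds (alkyllithiums, low-valent palladium). The real difficulty is regiochemical. The indole needs a 1,2,3,5-tetrasubstituted benzene ring (N on C7a, C on C3a, OMe on C4, Br on C6), the biaryl bond at indole C3 is crowded by the methoxy group, and each terminal ring must carry exactly one bromine. The key step exploits the fact that N1 and C3 sit on the neighbouring benzenoid carbons C7a and C3a, with the OMe-bearing C4 next to C3a. This is the pattern produced when a nitrogen nucleophile adds to the remote carbon of a 3-methoxyaryne and the aryl anion beside oxygen then forms the C–C bond. The remaining N1–C2(H)–C3(oxazolyl) unit has the atom sequence of a 3-hetaryl-2H-azirine.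

## Logic of the disconnections

22 ⇒ 21. Only the pyrrole N–CH2 bond of the N,O-acetal protecting group is cut. The pyrrole nitrogen has to be masked through the aryne step, the metalation and the oxazole closure, and a fluoride-labile group can be removed without touching C–Br or the indole. The forward step must cleave at silicon cleanly and must not stall at the N-hydroxymethyl stage.

21 ⇒ 6 + 19 (through 20). The indole bonds N1–C7a and C3–C3a are cut. This removes the whole five-membered ring of the indole in one operation and divides the molecule into two pieces of similar size. The benzenoid substituents then come from a simple phenol, and N1, C2, C3 and the complete oxazole–pyrrole arm come from 19. The forward step requires that nitrogen adds to the aryne carbon remote from OMe, that the azirine nitrogen competes successfully with the pyrrole and oxazole rings as aryne traps, and that the N–H product is not arylated further. The pyrrole bromine is already present in 19; it blocks the second α-position of the pyrrole, which makes that ring a poorer diene toward 20, and it removes any need for electrophilic bromination next to the methoxyindole.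

19 ⇒ 17 ⇒ 16 (through 18). The N–CH2 bond of the three-membered ring is cut (Neber closure), then the C=N bond back to the ketone. This avoids azide chemistry and reduces the strained ring to an ordinary methyl ketone. The forward step requires deprotonation of the methyl group of 18 by a non-nucleophilic base in an aprotic medium, so that the azirine is not consumed by addition.

16 ⇒ 14 (through 15). The bond between oxazole C5 and the acyl carbon is cut. With C2 substituted, C5–H is the most acidic position of 14, so the two-carbon unit can be attached by deprotonation and acylation. The base must not attack or exchange the pyrrole C–Br bond, and the acylation must stop at the ketone.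

14 ⇒ 11 (through 12 and 13). The oxazole O1–C5 bond and the C4=C5 unsaturation are cut, leading back to an acyclic amido acetal. The forward closure has to be run without strong acid and with the pyrrole nitrogen already blocked. A free pyrrole N–H would add to the unmasked aldehyde to give a six-membered cyclic hemiaminal, and strong acid would direct the oxocarbenium ion to pyrrole C3.

11 ⇒ 10 ⇒ 7 + 8 (through 9). The pyrrole N–CH2 bond and then the amide C–N bond are cut. Both pieces are simple, and the bromine comes in regiochemically defined form with 7. The N-alkylation has to distinguish the pyrrole N–H from the amide N–H, which their different acidities allow.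

6 ⇒ 3 ⇒ 2 ⇒ 1 (through 4 and 5). In turn the O–S bond, the aryl C–Si bond (traced to an O–Si bond by a 1,3-silyl shift), and the C–I bond are cut. An alkyllithium-based directed ortho-lithiation would attack the C–Br bond. An iodine placed ortho to the phenol oxygen gives a site-specific handle instead, because iodine–lithium exchange is much faster than bromine–lithium exchange. The forward sequence requires ortho-selective iodination of 1 and exactly one equivalent of alkyllithium.

## Other disconnections considered

Alternative 1: The cut lies inside the oxazole, at N3–C4 and O1–C2. The product is the bis-Boc compound A1, tert-butyl 6-bromo-3-{2-[1-(tert-butoxycarbonyl)pyrrol-2-yl]oxazol-5-yl}-4-methoxyindole-1-carboxylate, traced to its isomer A2, the 5-indolyl-3-pyrrolylisoxazole.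
- Forward key step: UV irradiation would break the weak N–O bond of A2, the acyl azirine would open at its C–C bond to a nitrile ylide, and closure through the carbonyl oxygen would give A1.
- In its favour: A2 should be available by a regioselective nitrile oxide–alkyne cycloaddition that joins the two halves in one step. The transposition is a reagent-free isomerisation suited to flow, and no organometallic reagent meets a C–Br bond.
- Against it here: the aryl bromide sits on the irradiated chromophore, so C–Br homolysis is a plausible competing process. The azirine/nitrile ylide manifold can also return to the isoxazole or drain to ketenimine-type products. Both N–H groups need masking and unmasking. The disconnection leaves the 4,6-disubstituted indole nucleus unsolved, and the pyrrole bromine would have to be added late or be irradiated as well.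
- Comparison, structure: the chosen plan goes further, since it creates the indole nucleus and fixes its substitution pattern. In convergence the two plans are equal.
- Comparison, mechanism: both rely on the strain of a 2H-azirine. In the alternative the azirine is transient and never handled, which is better than isolating 19. Excited-state chemistry beside C–Br bonds is, however, harder to predict than polar addition to 20.
- Comparison, step economy: the alternative is judged no shorter, because the indole, its alkyne, the nitrile oxide precursor and two carbamate operations are all needed.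

Alternative 2: The cut is at oxazole C4–C5 and O1–C2, with the oxazole built on the indole C3 carbonyl. The product A3, 5-(6-bromo-4-methoxy-1-{[2-(trimethylsilyl)ethoxy]methyl}indol-3-yl)oxazole, would come from the protected indole-3-carbaldehyde A4 and tosylmethyl isocyanide A5.
- Forward key step: carbonate-mediated addition of the anion of A5 to A4, closure of the alkoxide on the isocyanide carbon, and loss of sulfinate. The pyrrole would then be attached at the acidic oxazole C2–H by metalation, halogenation and cross-coupling.
- In its favour: every step has close precedent, so in predictability this alternative is better than the chosen plan. Late attachment of the pyrrole also makes it better for analogue work.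
- Against it here: 2-metalated oxazoles equilibrate with ring-opened isocyano enolates, so C2 halogenation can be accompanied by substitution at C4. The coupling needs zerovalent palladium beside the indole C6–Br bond. The pyrrole bromine must come from a labile bromopyrrolyl metal reagent or from late bromination beside the methoxyindole. The sequence is linear, and the indole nucleus must still be bought or made.
- Comparison, structure: the chosen plan builds the indole and places both benzenoid substituents from a phenol; the alternative decorates an existing indole.
- Comparison, mechanism: well-charted polar and palladium steps stand against an aryne annulation that is less well charted for hetaryl azirines.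
- Comparison, step economy: about seven or eight operations from the indole (protection, formylation, oxazole formation, C2 halogenation, coupling, bromination, deprotection). This equals the longest linear sequence of the chosen plan if the indole is purchased and exceeds it if not.

Alternative 3: The cut is at indole N1–C2 and C3–C3a. The product A6, the 2-(trimethylsilyl)indole, would come from 5-bromo-2-iodo-3-methoxyaniline A7 and the oxazolyl silylalkyne A8.
- Forward key step: oxidative addition of zerovalent palladium into the C–I bond of A7, syn-insertion of A8 with the bulky silyl group placed on the future C2, and C–N reductive elimination.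
- In its favour: the same C3–C3a bond is formed, with regiochemistry set by the silyl group in a catalytic and well-understood process. A8 is a bench-stable alkyne, clearly better to handle than the strained 19. The C2 silyl group could be removed by the same fluoride that removes the N-protecting group, so on this point the plans are equal.
- Against it here: the iodine of A7 lies between the amino and methoxy groups. This doubly ortho-substituted position slows oxidative addition and insertion, and at the temperatures then needed the C–Br bond may start to react. A7 is itself a regiochemical problem, because iodination of the corresponding bromoanisidine has three activated positions.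
- Comparison, structure: both plans build the five-membered ring onto a benzenoid precursor. The chosen plan takes the 1,2,3,5-pattern from the regiochemistry of the aryne; the alternative must pre-install three contiguous substituents.
- Comparison, mechanism: the alternative is the better understood. The chosen plan uses no transition metal and so raises no C–Br chemoselectivity question.
- Comparison, step economy: roughly equal. A8 needs C5 halogenation and a Sonogashira coupling where the chosen plan needs acylation, oximation and Neber closure, and A7 needs about as many steps as 6.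

Key step: step 10

Remark: 5-bromo-1H-pyrrole-2-carboxylic acid (7) is taken to be a purchasable compound, so the pyrrole bromine is a spectator from the first step; SEM = [2-(trimethylsilyl)ethoxy]methyl.

## Route

Step 1
Reactants: 1 4-bromo-2-methoxyphenol
Product: 2 4-bromo-2-iodo-6-methoxyphenol
Conditions: I2, NaHCO3, THF/H2O, 0 °C → rt
Reagents that add atoms: iodine, II
Why: Electrophilic aromatic iodination on the phenoxide manifold; the oxido group outweighs methoxy and bromine, its para position is blocked by bromine, so iodine should enter the only free ortho position, and the mildly basic medium keeps reaction away from the position para to the methoxy group.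

Step 2
Reactants: 2 4-bromo-2-iodo-6-methoxyphenol
Product: 3 (4-bromo-2-iodo-6-methoxyphenoxy)trimethylsilane
Conditions: (Me3Si)2NH (0.6 equiv), THF, 65 °C; evaporate
Reagents that add atoms: hexamethyldisilazane, C[Si](C)(C)N[Si](C)(C)C
Why: O-Silylation of the phenol with hexamethyldisilazane; ammonia is the only by-product, so evaporation should leave a silyl ether dry enough for the organolithium step.

Step 3
Reactants: 3 (4-bromo-2-iodo-6-methoxyphenoxy)trimethylsilane
Product: 6 4-bromo-2-methoxy-6-(trimethylsilyl)phenyl trifluoromethanesulfonate, via aryllithium 4 (not isolated), via lithium phenoxide 5 (not isolated)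
Conditions: n-BuLi (1.0 equiv), THF, −78 °C → −40 °C; Tf2O, −78 °C → rt
Reagents that add atoms: trifluoromethanesulfonic anhydride, O=S(=O)(OS(=O)(=O)C(F)(F)F)C(F)(F)F
Why: Iodine–lithium exchange is much faster than bromine–lithium exchange at −78 °C, so one equivalent of n-BuLi should lithiate only the carbon ortho to the silyloxy group (4). An anionic 1,3 O→C silyl shift (retro-Brook rearrangement) then gives the C-silyl phenoxide 5, which is triflated in the same flask. No free alkyllithium remains after the exchange, which is why the C–Br bond should survive where a directed ortho-lithiation with sec-BuLi would not.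

Step 4
Reactants: 7 5-bromo-1H-pyrrole-2-carboxylic acid; 8 2,2-dimethoxyethanamine (aminoacetaldehyde dimethyl acetal)
Product: 10 5-bromo-N-(2,2-dimethoxyethyl)-1H-pyrrole-2-carboxamide, via acyl imidazole 9 (not isolated)
Conditions: CDI, THF, rt; then 8, rt
Reagents that add atoms: none
Why: Amide formation through the acyl imidazole (CDI activation); the pyrrole N–H is not acylated without base, and imidazole and CO2 are the only by-products.

Step 5
Reactants: 10 5-bromo-N-(2,2-dimethoxyethyl)-1H-pyrrole-2-carboxamide
Product: 11 5-bromo-N-(2,2-dimethoxyethyl)-1-SEM-pyrrole-2-carboxamide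
Conditions: NaH (1.05 equiv), DMF, 0 °C; SEMCl, 0 °C → rt
Reagents that add atoms: 2-(trimethylsilyl)ethoxymethyl chloride, C[Si](C)(C)CCOCCl
Why: N-Alkylation of the pyrrolide; the N–H of a 2-acyl-5-bromopyrrole is several pKa units more acidic than the secondary amide N–H, so one equivalent of NaH should deprotonate only the pyrrole. The nitrogen must be blocked here because an N-unsubstituted pyrrole-2-carboxamide would trap the aldehyde of step 6 as a six-membered cyclic hemiaminal instead of closing the oxazole.

Step 6
Reactants: 11 5-bromo-N-(2,2-dimethoxyethyl)-1-SEM-pyrrole-2-carboxamide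
Product: 14 2-(5-bromo-1-SEM-pyrrol-2-yl)oxazole, via aldehyde 12 (not isolated), via bromooxazoline 13 (not isolated)
Conditions: Amberlyst-15, acetone/H2O, rt, filter, evaporate (toluene azeotrope); PPh3, (BrCl2C)2, 2,6-di-tert-butylpyridine, CH2Cl2, 0 °C → rt; DBU, MeCN, rt
Reagents that add atoms: none
Why: Mild acetal hydrolysis followed by a Robinson–Gabriel-type cyclodehydration under non-acidic conditions: Ph3PBr2 formed in situ lets the amide oxygen close on the activated aldehyde carbon of 12 to give bromooxazoline 13, and DBU eliminates HBr to aromatise. Strong protic acid is avoided because it would remove the SEM group and divert the oxocarbenium ion to pyrrole C3 (Pomeranz–Fritsch-type closure).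

Step 7
Reactants: 14 2-(5-bromo-1-SEM-pyrrol-2-yl)oxazole
Product: 16 1-[2-(5-bromo-1-SEM-pyrrol-2-yl)oxazol-5-yl]ethanone, via oxazolylmagnesium chloride 15 (not isolated)
Conditions: TMPMgCl·LiCl (1.2 equiv), THF, −30 °C → 0 °C; MeC(O)N(OMe)Me, −30 °C → rt; aq. NH4Cl
Reagents that add atoms: N-methoxy-N-methylacetamide, CC(=O)N(C)OC
Why: Directed C–H magnesiation followed by a Weinreb ketone synthesis; with C2 substituted, the oxazole C5–H is the most acidic proton of 14, the hindered amide base should neither exchange nor attack the pyrrole C–Br bond, and the N-methoxy-N-methyl amide stops the addition at the ketone stage.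

Step 8
Reactants: 16 1-[2-(5-bromo-1-SEM-pyrrol-2-yl)oxazol-5-yl]ethanone
Product: 17 1-[2-(5-bromo-1-SEM-pyrrol-2-yl)oxazol-5-yl]ethanone oxime (E/Z mixture)
Conditions: NH2OH·HCl, NaOAc, EtOH, 50 °C
Reagents that add atoms: hydroxylamine hydrochloride, Cl.NO
Why: Condensation of the ketone with hydroxylamine under acetate buffering; the oxime geometry is immaterial because the Neber closure that follows does not depend on it.

Step 9
Reactants: 17 1-[2-(5-bromo-1-SEM-pyrrol-2-yl)oxazol-5-yl]ethanone oxime
Product: 19 3-[2-(5-bromo-1-SEM-pyrrol-2-yl)oxazol-5-yl]-2H-azirine, via oxime mesylate 18 (not isolated)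
Conditions: MsCl, Et3N, CH2Cl2, 0 °C; DBU, 0 °C → rt
Reagents that add atoms: none
Why: Neber reaction: mesylation makes the oxime oxygen a leaving group, DBU removes a methyl proton (acidified by the C=N bond and the electron-poor oxazol-5-yl group), and the carbanion displaces mesylate at nitrogen to close the three-membered ring. The aprotic medium and non-nucleophilic base should prevent the alcohol addition that otherwise carries the azirine on to an α-amino ketone.

Step 10
Reactants: 6 4-bromo-2-methoxy-6-(trimethylsilyl)phenyl trifluoromethanesulfonate; 19 3-[2-(5-bromo-1-SEM-pyrrol-2-yl)oxazol-5-yl]-2H-azirine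
Product: 21 5-(6-bromo-4-methoxy-1H-indol-3-yl)-2-(5-bromo-1-SEM-pyrrol-2-yl)oxazole, via aryne 20 (not isolated)
Conditions: CsF (3 equiv), MeCN, 60 °C; 6 (1.2 equiv) added slowly
Reagents that add atoms: none
Why: Fluoride desilylates 6 and expels triflate to give aryne 20. The azirine nitrogen of 19 adds to the aryne carbon remote from the methoxy group (N1–C7a), the site favoured in an inductively distorted 3-alkoxyaryne, which leaves the aryl anion beside oxygen. That anion attacks the C=N carbon of the N-arylazirinium unit (C3–C3a, formally a 4-exo-trig closure to a fused azabicyclobutane); cleavage of the strained internal C3–N bond with loss of a proton from the former CH2 then gives the five-membered ring, a net stepwise [3+2] annulation. Protonation of the indolide by the medium should give 21 with C2 unsubstituted and the oxazole on C3. The closest known reaction type is the fluoride-mediated annulation of arynes from 2-silylaryl triflates with 3-aryl-2H-azirines to N-unsubstituted indoles at about 60 °C. No stereocentre is formed. The step needs regioselectivity at the aryne (secured by the methoxy group), chemoselectivity against Diels–Alder capture of 20 (the pyrrole is substituted at both α-positions and the oxazole at C2 and C5), and no N-arylation of 21 (slow addition of 6 and a temperature at which protonation should outrun arylation). Both C–Br bonds are inert to fluoride and to the aryne.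

Step 11
Reactants: 21 5-(6-bromo-4-methoxy-1H-indol-3-yl)-2-(5-bromo-1-SEM-pyrrol-2-yl)oxazole
Product: 22 5-(6-bromo-4-methoxy-1H-indol-3-yl)-2-(5-bromo-1H-pyrrol-2-yl)oxazole
Conditions: Bu4NF (excess), THF, 65 °C
Reagents that add atoms: none
Why: Fluoride-induced SEM cleavage: attack at silicon releases ethene and an N-(oxidomethyl)pyrrole that loses formaldehyde, helped by the pyrrolide being stabilised by the flanking bromine and oxazole. Neither C–Br bond nor the indole should be affected.

## Compound list

1 | 4-bromo-2-methoxyphenol | COc1cc(Br)ccc1O | starting material
2 | 4-bromo-2-iodo-6-methoxyphenol | COc1cc(Br)cc(I)c1O | intermediate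
3 | (4-bromo-2-iodo-6-methoxyphenoxy)trimethylsilane | COc1cc(Br)cc(I)c1O[Si](C)(C)C | intermediate
4 | [5-bromo-3-methoxy-2-(trimethylsilyloxy)phenyl]lithium (not isolated) | COc1cc(Br)cc([Li])c1O[Si](C)(C)C | intermediate
5 | lithium 4-bromo-2-methoxy-6-(trimethylsilyl)phenoxide (not isolated) | COc1cc(Br)cc([Si](C)(C)C)c1[O-].[Li+] | intermediate
6 | 4-bromo-2-methoxy-6-(trimethylsilyl)phenyl trifluoromethanesulfonate | COc1cc(Br)cc([Si](C)(C)C)c1OS(=O)(=O)C(F)(F)F | intermediate
7 | 5-bromo-1H-pyrrole-2-carboxylic acid | OC(=O)c1ccc(Br)[nH]1 | starting material
8 | 2,2-dimethoxyethanamine | COC(OC)CN | starting material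
9 | (5-bromo-1H-pyrrol-2-yl)(imidazol-1-yl)methanone (not isolated) | O=C(c1ccc(Br)[nH]1)n1ccnc1 | intermediate
10 | 5-bromo-N-(2,2-dimethoxyethyl)-1H-pyrrole-2-carboxamide | COC(OC)CNC(=O)c1ccc(Br)[nH]1 | intermediate
11 | 5-bromo-N-(2,2-dimethoxyethyl)-1-{[2-(trimethylsilyl)ethoxy]methyl}pyrrole-2-carboxamide | COC(OC)CNC(=O)c1ccc(Br)n1COCC[Si](C)(C)C | intermediate
12 | 5-bromo-N-(2-oxoethyl)-1-{[2-(trimethylsilyl)ethoxy]methyl}pyrrole-2-carboxamide (not isolated) | O=CCNC(=O)c1ccc(Br)n1COCC[Si](C)(C)C | intermediate
13 | 5-bromo-2-(5-bromo-1-{[2-(trimethylsilyl)ethoxy]methyl}pyrrol-2-yl)-4,5-dihydrooxazole (racemic, not isolated) | BrC1CN=C(O1)c1ccc(Br)n1COCC[Si](C)(C)C | intermediate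
14 | 2-(5-bromo-1-{[2-(trimethylsilyl)ethoxy]methyl}pyrrol-2-yl)oxazole | C[Si](C)(C)CCOCn1c(Br)ccc1-c1ncco1 | intermediate
15 | [2-(5-bromo-1-{[2-(trimethylsilyl)ethoxy]methyl}pyrrol-2-yl)oxazol-5-yl]magnesium chloride (LiCl complex, not isolated) | C[Si](C)(C)CCOCn1c(Br)ccc1-c1ncc([Mg]Cl)o1 | intermediate
16 | 1-[2-(5-bromo-1-{[2-(trimethylsilyl)ethoxy]methyl}pyrrol-2-yl)oxazol-5-yl]ethanone | CC(=O)c1cnc(-c2ccc(Br)n2COCC[Si](C)(C)C)o1 | intermediate
17 | 1-[2-(5-bromo-1-{[2-(trimethylsilyl)ethoxy]methyl}pyrrol-2-yl)oxazol-5-yl]ethanone oxime (E/Z mixture) | CC(=NO)c1cnc(-c2ccc(Br)n2COCC[Si](C)(C)C)o1 | intermediate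
18 | O-methanesulfonyl oxime of 16 (E/Z mixture, not isolated) | CC(=NOS(C)(=O)=O)c1cnc(-c2ccc(Br)n2COCC[Si](C)(C)C)o1 | intermediate
19 | 3-[2-(5-bromo-1-{[2-(trimethylsilyl)ethoxy]methyl}pyrrol-2-yl)oxazol-5-yl]-2H-azirine | C1N=C1c1cnc(-c2ccc(Br)n2COCC[Si](C)(C)C)o1 | intermediate
20 | 5-bromo-3-methoxybenzyne (5-bromo-3-methoxy-1,2-didehydrobenzene, not isolated) | COC1=CC(Br)=CC#C1 | intermediate
21 | 5-(6-bromo-4-methoxy-1H-indol-3-yl)-2-(5-bromo-1-{[2-(trimethylsilyl)ethoxy]methyl}pyrrol-2-yl)oxazole | COc1cc(Br)cc2[nH]cc(-c3cnc(-c4ccc(Br)n4COCC[Si](C)(C)C)o3)c12 | intermediate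
22 | 5-(6-bromo-4-methoxy-1H-indol-3-yl)-2-(5-bromo-1H-pyrrol-2-yl)oxazole | COc1cc(Br)cc2[nH]cc(-c3cnc(-c4ccc(Br)[nH]4)o3)c12 | target

## Step count and least certain steps

Total: 11 steps. Longest linear sequence: 8 steps (7 → 22, steps 4 to 11). The aryne branch (1 → 6) has 3 steps and joins at step 10.

Step 10 (key step). The hetaryl azirine nitrogen is a weak nucleophile, so the aryne may be consumed by oligomerisation or by cycloaddition across the pyrrole or oxazole ring before it is captured. The N–H product may be arylated by further aryne. Fluoride at 60 °C may degrade the azirine. Closure of the aryl anion at the CH2 carbon instead of the C=N carbon would lead to the 2-substituted isomer. A C2-unsubstituted hetaryl azirine also lies outside the best-documented substrates for this annulation. The fallback sets out from 14 and returns at 21, and it makes the indole–oxazole bond by Negishi coupling instead of building the indole. 14 is magnesiated as in step 7 to 15 and transmetalated with ZnCl2 to [2-(5-bromo-1-SEM-pyrrol-2-yl)oxazol-5-yl]zinc chloride F1. Purchased 6-bromo-4-methoxy-1H-indole F2 is iodinated at C3 (I2, KOH, DMF) to 6-bromo-3-iodo-4-methoxy-1H-indole F3 and protected (Boc2O, DMAP) as tert-butyl 6-bromo-3-iodo-4-methoxyindole-1-carboxylate F4. Coupling of F1 with F4 (Pd(PPh3)4, THF, rt) should give tert-butyl 6-bromo-3-[2-(5-bromo-1-SEM-pyrrol-2-yl)oxazol-5-yl]-4-methoxyindole-1-carboxylate F5, because the C–I bond should undergo oxidative addition well before either C–Br bond. K2CO3 in MeOH then removes the carbamate and returns the route to 21.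

Step 9. The methyl protons of 18 are only moderately acidic, so deprotonation may be slower than Beckmann rearrangement or fragmentation of the oxime sulfonate. The C2-unsubstituted azirine may also be lost by dimerisation or by addition of the amidine base. The fallback sets out from 14 and returns at 19, reaching the azirine by thermolysis of a vinyl azide. 15 is quenched with DMF to give 2-(5-bromo-1-SEM-pyrrol-2-yl)oxazole-5-carbaldehyde F6. Seyferth–Gilbert homologation with the Ohira–Bestmann reagent (K2CO3, MeOH) should give 2-(5-bromo-1-SEM-pyrrol-2-yl)-5-ethynyloxazole F7. Ag2CO3-catalysed Markovnikov hydroazidation (Me3SiN3, H2O, DMSO) should give 5-(1-azidovinyl)-2-(5-bromo-1-SEM-pyrrol-2-yl)oxazole F8. Heating F8 in dilute toluene at about 90 °C expels N2 and closes 19. The azide is kept in solution, on small scale and behind a shield; this hazard is the reason the route is held in reserve.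

Step 11. Attack at silicon may be slow on a pyrrole flanked by bromine and oxazole. The cleavage may stall at the N-hydroxymethyl stage, or formaldehyde may add back to the free N–H groups. Prolonged heating with basic fluoride may also erode the bromopyrrole. The fallback sets out from 21 and returns at 22, and it cleaves the acetal C–O bond with a Lewis acid instead of attacking silicon with fluoride. BF3·OEt2 in CH2Cl2 at 0 °C should give [2-bromo-5-[5-(6-bromo-4-methoxy-1H-indol-3-yl)oxazol-2-yl]pyrrol-1-yl]methanol F9, which is isolated. Aqueous NH3 in MeOH then removes formaldehyde to give 22.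

## Further compounds

F1 | step 10 | [2-(5-bromo-1-{[2-(trimethylsilyl)ethoxy]methyl}pyrrol-2-yl)oxazol-5-yl]zinc chloride | C[Si](C)(C)CCOCn1c(Br)ccc1-c1ncc([Zn]Cl)o1
F2 | step 10 | 6-bromo-4-methoxy-1H-indole (purchased) | COc1cc(Br)cc2[nH]ccc12
F3 | step 10 | 6-bromo-3-iodo-4-methoxy-1H-indole | COc1cc(Br)cc2[nH]cc(I)c12
F4 | step 10 | tert-butyl 6-bromo-3-iodo-4-methoxyindole-1-carboxylate | COc1cc(Br)cc2n(C(=O)OC(C)(C)C)cc(I)c12
F5 | step 10 | tert-butyl 6-bromo-3-[2-(5-bromo-1-{[2-(trimethylsilyl)ethoxy]methyl}pyrrol-2-yl)oxazol-5-yl]-4-methoxyindole-1-carboxylate | COc1cc(Br)cc2n(C(=O)OC(C)(C)C)cc(-c3cnc(-c4ccc(Br)n4COCC[Si](C)(C)C)o3)c12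
F6 | step 9 | 2-(5-bromo-1-{[2-(trimethylsilyl)ethoxy]methyl}pyrrol-2-yl)oxazole-5-carbaldehyde | O=Cc1cnc(-c2ccc(Br)n2COCC[Si](C)(C)C)o1
F7 | step 9 | 2-(5-bromo-1-{[2-(trimethylsilyl)ethoxy]methyl}pyrrol-2-yl)-5-ethynyloxazole | C#Cc1cnc(-c2ccc(Br)n2COCC[Si](C)(C)C)o1
F8 | step 9 | 5-(1-azidovinyl)-2-(5-bromo-1-{[2-(trimethylsilyl)ethoxy]methyl}pyrrol-2-yl)oxazole | C=C(N=[N+]=[N-])c1cnc(-c2ccc(Br)n2COCC[Si](C)(C)C)o1
F9 | step 11 | [2-bromo-5-[5-(6-bromo-4-methoxy-1H-indol-3-yl)oxazol-2-yl]pyrrol-1-yl]methanol | COc1cc(Br)cc2[nH]cc(-c3cnc(-c4ccc(Br)n4CO)o3)c12
A1 | alternative 1 | tert-butyl 6-bromo-3-{2-[1-(tert-butoxycarbonyl)pyrrol-2-yl]oxazol-5-yl}-4-methoxyindole-1-carboxylate | COc1cc(Br)cc2n(C(=O)OC(C)(C)C)cc(-c3cnc(-c4cccn4C(=O)OC(C)(C)C)o3)c12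
A2 | alternative 1 | tert-butyl 6-bromo-3-{3-[1-(tert-butoxycarbonyl)pyrrol-2-yl]isoxazol-5-yl}-4-methoxyindole-1-carboxylate | COc1cc(Br)cc2n(C(=O)OC(C)(C)C)cc(-c3cc(-c4cccn4C(=O)OC(C)(C)C)no3)c12
A3 | alternative 2 | 5-(6-bromo-4-methoxy-1-{[2-(trimethylsilyl)ethoxy]methyl}indol-3-yl)oxazole | COc1cc(Br)cc2n(COCC[Si](C)(C)C)cc(-c3cnco3)c12
A4 | alternative 2 | 6-bromo-4-methoxy-1-{[2-(trimethylsilyl)ethoxy]methyl}indole-3-carbaldehyde | COc1cc(Br)cc2n(COCC[Si](C)(C)C)cc(C=O)c12
A5 | alternative 2 | tosylmethyl isocyanide | Cc1ccc(cc1)S(=O)(=O)C[N+]#[C-]
A6 | alternative 3 | 5-[6-bromo-4-methoxy-2-(trimethylsilyl)-1H-indol-3-yl]-2-(1-{[2-(trimethylsilyl)ethoxy]methyl}pyrrol-2-yl)oxazole | COc1cc(Br)cc2[nH]c([Si](C)(C)C)c(-c3cnc(-c4cccn4COCC[Si](C)(C)C)o3)c12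
A7 | alternative 3 | 5-bromo-2-iodo-3-methoxyaniline | COc1cc(Br)cc(N)c1I
A8 | alternative 3 | 5-[(trimethylsilyl)ethynyl]-2-(1-{[2-(trimethylsilyl)ethoxy]methyl}pyrrol-2-yl)oxazole | C[Si](C)(C)C#Cc1cnc(-c2cccn2COCC[Si](C)(C)C)o1
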